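## The problem

Sideroxylonal C is a 2-arylchroman: ring C is fused to the phloroglucinol-derived ring A and carries ring B, a second formylated phloroglucinol, at C2 (chroman numbering O1, C2, C3, C4, C4a, C5–C8, C8a; ring B is C1'–C6'). Between the two arenes the skeleton is only the chain C2–C3–C4, with an isopropyl group on C3 and an isobutyl group on C4. The three stereocentres are contiguous and all trans (2R,3R,4R). C4 has no neighbour from which it could be set and must come from an enantioselective reaction. C3 is alpha to a carbonyl group in any lactone precursor and can be set or corrected relative to C4, and C2 can be set last relative to C3. The four aldehydes and five phenols are incompatible with organometallic reagents, hydrides and strong base, so the rings must travel as methyl ethers without formyl groups, and the aldehydes must be put on at the end at the four free positions C6, C8, C3' and C5'. The O1–C2 bond is a benzylic ether to a ring with oxygen donors ortho, ortho and para to C2. That makes it acid-labile late in the route, and the same feature lets C2 be a carbinol in an open 1,3-diarylpropane that ionises and is captured by the ring A phenol.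

## Retrosynthesis

**Formyl groups and methyl ethers (16 to 15 to 14).** The four C–CHO bonds at C6, C8, C3' and C5' and the five phenolic O–H bonds are removed first. Carrying formyl groups or their precursors through the route was set aside: every earlier step uses an organometallic reagent or a hydride, and ring B must stay electron-rich for the ring closure. Target 16 is thereby reduced to pentamethyl ether 14, which has no carbonyl group. The forward reactions are a fourfold Rieche formylation of 14 to 15, where each free position lies between two oxygen donors so there is no regiochemical choice, and cleavage of five methyl ethers, each ortho to a formyl group.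

**O1–C2 (14 to 13).** Ring C is opened at the benzylic ether bond. The neighbouring cut C2–C1' on the closed ring would set C2 by attack on an oxocarbenium ion next to a branched centre, with no chance to correct the result. The cut C4–C4a would need a secondary cation without stabilisation. O1–C2 is the one bond the molecule itself makes ionisable. The precursor, diol 13, is acyclic and has only two stereocentres that matter, because both carbinol epimers give the same cation. The forward step must close the ring with ring B trans to the isopropyl group and must not touch C3 and C4.

**C2–C1' (13 to 10 and 12, from 11).** Ring B arrives complete as aryllithium 12, made from 1,3,5-trimethoxybenzene 11, and adds to lactol 10 through its open aldehyde form. Adding 12 to lactone 9 and reducing the ketone would take the same number of steps, but it passes through a hindered aryl ketone with an epimerisable C3, so the lactol is preferred. The forward reaction has to add to a hindered aldehyde faster than it enolises it.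

**Oxidation level (10 to 9).** No skeletal bond is cut. Lactone 9 is the form in which C3 is alpha to a carbonyl group on a rigid ring and can be equilibrated against C4. A half-reduction is all that is asked.

**C3–isopropyl (9 to 7 to 5, from 3 and 4).** Direct alkylation of the enolate of 3 with a secondary isopropyl halide would be one step, but it is weak. Substitution at a secondary carbon competes with elimination, and an aryl ester enolate opens to a ketene at the temperature such an alkylation needs. The three carbons are therefore taken from acetone 4 in an aldol addition to give 5, followed by dehydration to alkylidene lactone 7 and hydrogenation. C3 is then moved to the trans configuration by base (8 to 9). This costs two extra steps and replaces a doubtful kinetic alkylation by three routine reactions and a thermodynamic control element.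

**C4–isobutyl (3 to 1 and 2).** The last cut removes the isobutyl group and the only stereocentre that needs an external source of chirality. Coumarin 1 is flat, commercial and already contains ring A and the three-carbon chain. Grignard reagent 2 is commercial. The forward reaction is a copper-catalysed enantioselective conjugate addition, which must overcome the low electrophilicity of a coumarin with two donor groups.

## Roads not taken

Alternative 1: Ring C is cut at C2–C3 and C4–C4a at once. A mixed acetal A2, in which the future C2 carries a methoxy group and the ring A aryloxy group, would be ionised by a chiral Brønsted acid to an O-aryl oxocarbenium ion. The isopropyl-bearing terminus of (E)-2,6-dimethylhepta-2,4-diene A3 would bond to the cationic carbon, and the allyl cation would be trapped by the ortho carbon of ring A to give chroman A1 with a 2-methylprop-1-enyl group at C4. Hydrogenation of A1 would give 14, so this road joins the chosen one two steps before the end.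
- Merits: it would be clearly shorter (about five steps) and more convergent, with two skeletal bonds, the ring and all three stereocentres formed in one operation. In step count it is better than the chosen plan.
- Weak points: the ion from A2 is close to a 2,4,6-trimethoxybenzyl cation and carries one of the best carbon nucleophiles available, so C-alkylation of ring A and acetal scrambling compete with capture by a hindered diene that itself polymerises in acid. The diene can be attacked at either end. The absolute configuration would rest on ion pairing of a very stabilised cation with a chiral anion, for which there is no close analogy with this substitution pattern.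
- Comparison: the chosen plan sets against the shorter road that each stereocentre is controlled by an element that can be argued from known behaviour (catalyst for C4, enolate equilibration for C3, allylic strain and reversibility for C2), and that a failure in one step does not put the other centres at risk.

Alternative 2: Ring B is built, not attached. C2'–C3' and C5'–C6' are cut, leaving a chroman with a malonate at C2, A5, and dimethyl 3-oxopentanedioate A6. The enolate of A6 would be acylated at both methylene carbons by the two ester groups of A5, and the triketone tautomer would enolise to phloroglucinol diester A4.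
- Merits: the two formyl carbons of ring B would already be in place at the ester level and the ring B hydroxyls would arise free. The fourfold formylation of an acid-labile 2-arylchroman, the weakest late step of the chosen route, would shrink to a twofold formylation of ring A. In this respect the alternative is better.
- Weak points: the malonate hydrogen of A5 is acidic and beta to O1, so the base needed for a double Claisen condensation would open ring C by beta-elimination and erase C2. Acylation by a hindered, branched malonate ester is uphill until the final aromatisation. A5 must be made with all three stereocentres and without an aryl group at C2 to help. Two salicylate-type esters must still be taken to aldehydes.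
- Comparison: the chosen plan brings ring B in complete as 12 in one C–C bond formation and uses its donor power to close ring C. It accepts the risk of step 8 and answers it with a staged formylation as fallback.

Alternative 3: The lactol of ring C is cut at C4–C4a and O1–C2. The enal, (E)-2-isopropyl-5-methylhex-2-enal A8, is the self-condensation dimer of the five-carbon aldehyde, and its partner is 3,5-dimethoxyphenol A9. With a chiral amine catalyst the iminium ion of A8 would be attacked at its beta carbon by the ortho carbon of A9, and the phenol would then close the hemiacetal to lactol A7, which is the same compound as 10.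
- Merits: in step economy this road is plainly better. It would reach in one step from two bulk chemicals what the chosen route reaches in five, and steps 6 to 9 could stay unchanged.
- Weak points: A8 is alpha-branched and beta-substituted. Such enals condense poorly with the secondary amine catalysts that are selective for linear enals, and the iminium ion has no strong preference for one geometry. C3 would arise from protonation of an enamine, so both the enantioselectivity at C4 and the 3,4-trans relationship are open.
- Comparison: the chosen plan pays four more steps to put C4 in with a catalytic reaction class established on coumarins and to fix C3 on a rigid lactone where the isomers can be equilibrated. If A8 could be shown to react selectively, A7 would replace steps 1 to 5 with no change to the rest.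

Key step: step 7

Remark on the chemistry: which enantiomer of the ferrocenyl diphosphine gives (4R)-3 on this coumarin cannot be read from the structure. The route assumes the enantiomer that does, to be fixed in a pilot run. All later stereocentres are set relative to C4.

## Route

Step 1
Reactants: 1 5,7-dimethoxycoumarin; 2 isobutylmagnesium bromide
Product: 3 (4R)-4-isobutyl-5,7-dimethoxychroman-2-one
Conditions: CuBr·SMe2 (5 mol%), one enantiomer of 1-[2-(dicyclohexylphosphino)ferrocenyl]ethyldiphenylphosphine (6 mol%), 2 (1.5 equiv, slow addition), CH2Cl2, −75 °C; then aq. NH4Cl
Reagents that add atoms: none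
Why: Copper-catalysed enantioselective conjugate addition of a Grignard reagent to a coumarin, a known reaction type. The diphosphine–copper complex transfers the isobutyl group to one face of C4, so C4 is set by the catalyst alone; low temperature and slow addition keep uncatalysed 1,2-addition to the lactone carbonyl in check.

Step 2
Reactants: 3 (4R)-4-isobutyl-5,7-dimethoxychroman-2-one; 4 acetone
Product: 5 (3S,4R)-3-(2-hydroxypropan-2-yl)-4-isobutyl-5,7-dimethoxychroman-2-one
Conditions: LiN(i-Pr)2 (1.1 equiv), THF, −78 °C; then 4 (3 equiv), −78 °C; AcOH quench at −78 °C
Reagents that add atoms: none
Why: Aldol addition of a lactone enolate to a ketone. Acetone should add anti to the C4 isobutyl group, which sits pseudo-axial to avoid the C5 methoxy group, giving the 3,4-trans adduct; the main route does not rely on this because C3 becomes trigonal in step 3. The cold acidic quench prevents retro-aldol cleavage and ring-opening of the aryl ester enolate.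

Step 3
Reactants: 5 (3S,4R)-3-(2-hydroxypropan-2-yl)-4-isobutyl-5,7-dimethoxychroman-2-one
Product: 7 (4S)-4-isobutyl-5,7-dimethoxy-3-(propan-2-ylidene)chroman-2-one, via tertiary mesylate 6 (not isolated)
Conditions: MsCl, Et3N, DMAP (cat.), CH2Cl2, 0 °C; then DBU, rt
Reagents that add atoms: none
Why: Dehydration of a beta-hydroxy lactone by mesylation and E1cB elimination. The sulfene pathway allows the tertiary alcohol to be sulfonylated and DBU removes the acidic C3 hydrogen to give the conjugated alkylidene lactone; a double-bond regioisomer, if formed, would converge in step 4. C4 is not touched, and its descriptor changes to S only because the trigonal C3 now outranks C4a.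

Step 4
Reactants: 7 (4S)-4-isobutyl-5,7-dimethoxy-3-(propan-2-ylidene)chroman-2-one
Product: 9 (3R,4R)-4-isobutyl-3-isopropyl-5,7-dimethoxychroman-2-one, via cis-lactone 8 (not isolated)
Conditions: H2 (10 bar), Pd(OH)2/C, EtOAc, rt; filter; then DBU (0.3 equiv), toluene, 60 °C
Reagents that add atoms: none
Why: Heterogeneous hydrogenation of an alpha-alkylidene lactone followed by base epimerisation of the alpha centre. Hydrogen should add anti to the pseudo-axial isobutyl group and give mainly cis-lactone 8; reversible enolisation with DBU should then move C3 to the 3,4-trans isomer 9, in which the two alkyl groups are anti on a pseudo-diaxial half-chair and the isobutyl group still avoids the C5 methoxy group. C3 is therefore set under thermodynamic control relative to C4.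

Step 5
Reactants: 9 (3R,4R)-4-isobutyl-3-isopropyl-5,7-dimethoxychroman-2-one
Product: 10 (3R,4R)-4-isobutyl-3-isopropyl-5,7-dimethoxychroman-2-ol (mixture of anomers)
Conditions: i-Bu2AlH (1.2 equiv), CH2Cl2, −78 °C; aq. potassium sodium tartrate
Reagents that add atoms: none
Why: Partial reduction of a lactone to a lactol with a dialkylaluminium hydride. The tetrahedral aluminium alkoxide of the aryl lactone is stable at −78 °C, so reduction stops at the aldehyde oxidation level; C3 and C4 are not touched.

Step 6
Reactants: 10 (3R,4R)-4-isobutyl-3-isopropyl-5,7-dimethoxychroman-2-ol; 11 1,3,5-trimethoxybenzene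
Product: 13 2-[(2R,3R)-1-hydroxy-5-methyl-2-(propan-2-yl)-1-(2,4,6-trimethoxyphenyl)hexan-3-yl]-3,5-dimethoxyphenol (both C1 epimers), via 2,4,6-trimethoxyphenyllithium 12 (not isolated)
Conditions: 11 (3.5 equiv), n-BuLi (3.3 equiv), THF, 0 °C; then 10, −78 °C → 0 °C; then H2O
Reagents that add atoms: none
Why: Ortho-lithiation of 11 between two methoxy groups and addition of the aryllithium to a lactol through its ring-opened aldehyde form, both known reaction types. The first equivalent of 12 deprotonates the lactol, which opens to the phenoxide aldehyde, and carbonyl addition at low temperature should outrun enolisation, so C3 is retained. The new carbinol centre is left uncontrolled on purpose because step 7 destroys it.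

Step 7
Reactants: 13 2-[(2R,3R)-1-hydroxy-5-methyl-2-(propan-2-yl)-1-(2,4,6-trimethoxyphenyl)hexan-3-yl]-3,5-dimethoxyphenol (both C1 epimers)
Product: 14 (2R,3R,4R)-4-isobutyl-3-isopropyl-5,7-dimethoxy-2-(2,4,6-trimethoxyphenyl)chroman
Conditions: camphorsulfonic acid (10 mol%), CH2Cl2 (0.02 M), 0 °C → rt
Reagents that add atoms: none
Why: This is the acid-catalysed cyclodehydration of a 1-aryl-3-(2-hydroxyaryl)propan-1-ol to a flavan, a known reaction type. Protonation of the benzylic hydroxyl of either epimer of 13 and loss of water give one planar cation delocalised into the three methoxy groups of ring B, so the carbinol configuration is irrelevant. Ring C closes by 6-exo-trig attack of the ring A phenol oxygen on C2, the C2=C1' bond of the quinoid cation lying outside the new ring. C2 is the only new stereocentre and is controlled by C3: allylic 1,3-strain with the flanking ortho-methoxy group holds C3–H in the plane of the cation, the tethered oxygen can only reach the face that carries C4, and the ring forms with H2 and H3 anti, that is with ring B trans to the isopropyl group. The closure is reversible under the same acid, so a 2,3-cis isomer that forms can reopen and drain to the 2,3-trans,3,4-trans isomer, the only one able to hold all three substituents pseudo-equatorial. The step needs O- over C-alkylation and intra- over intermolecular capture: the ring A carbons cannot reach C2 through a reasonable ring, the methoxy oxygen at the other ortho position would have to lose a methyl group, and high dilution suppresses Friedel–Crafts attack by a second molecule. C3 and C4 stay untouched as long as the cation is trapped faster than it loses the C3 proton, which the mild acid and the fast six-membered closure should secure.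

Step 8
Reactants: 14 (2R,3R,4R)-4-isobutyl-3-isopropyl-5,7-dimethoxy-2-(2,4,6-trimethoxyphenyl)chroman
Product: 15 (2R,3R,4R)-2-(3,5-diformyl-2,4,6-trimethoxyphenyl)-4-isobutyl-3-isopropyl-5,7-dimethoxychroman-6,8-dicarbaldehyde
Conditions: Cl2CHOMe (12 equiv), TiCl4 (12 equiv), CH2Cl2, premixed at −78 °C, 14 added last, −78 °C → 0 °C; then 1 M HCl, 0 °C
Reagents that add atoms: dichloromethyl methyl ether, COC(Cl)Cl; water, O
Why: Rieche formylation (electrophilic aromatic substitution by the TiCl4-activated dichloromethyl ether, then hydrolysis of the alpha-chloro ether). The four free positions C6, C8, C3' and C5' each lie between two oxygen donors and are the only ones open, so regiochemistry is not in question, and excess reagent drives the second formylation of each ring. Premixing the reagents and adding 14 cold should let the first formylation of ring B, which switches off ionisation of O1–C2, outrun Lewis-acid opening of ring C.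

Step 9
Reactants: 15 (2R,3R,4R)-2-(3,5-diformyl-2,4,6-trimethoxyphenyl)-4-isobutyl-3-isopropyl-5,7-dimethoxychroman-6,8-dicarbaldehyde
Product: 16 sideroxylonal C, (2R,3R,4R)-2-(3,5-diformyl-2,4,6-trihydroxyphenyl)-5,7-dihydroxy-4-isobutyl-3-isopropylchroman-6,8-dicarbaldehyde
Conditions: BBr3 (12 equiv), CH2Cl2, −78 °C → rt; then ice-water
Reagents that add atoms: none
Why: Cleavage of aryl methyl ethers by BBr3. Each of the five methoxy groups is ortho to a formyl group and is activated by chelation of boron between ether and carbonyl oxygen while bromide attacks the methyl carbon; aqueous work-up frees the phenols. The stereocentres are not involved, and O1–C2 is far less ionisable than in 14 because ring B now carries two formyl groups.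

## Compound list

1 | 5,7-dimethoxycoumarin | COc1cc(OC)c2ccc(=O)oc2c1 | starting material
2 | isobutylmagnesium bromide | CC(C)C[Mg]Br | starting material
3 | (4R)-4-isobutyl-5,7-dimethoxychroman-2-one | CC(C)C[C@H]1c2c(OC)cc(OC)cc2OC(=O)C1 | intermediate
4 | acetone | CC(C)=O | starting material
5 | (3S,4R)-3-(2-hydroxypropan-2-yl)-4-isobutyl-5,7-dimethoxychroman-2-one | CC(C)C[C@H]1c2c(OC)cc(OC)cc2OC(=O)[C@@H]1C(C)(C)O | intermediate
6 | 2-[(3S,4R)-4-isobutyl-5,7-dimethoxy-2-oxochroman-3-yl]propan-2-yl methanesulfonate | CC(C)C[C@H]1c2c(OC)cc(OC)cc2OC(=O)[C@@H]1C(C)(C)OS(C)(=O)=O | intermediate (not isolated)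
7 | (4S)-4-isobutyl-5,7-dimethoxy-3-(propan-2-ylidene)chroman-2-one | CC(C)C[C@H]1c2c(OC)cc(OC)cc2OC(=O)C1=C(C)C | intermediate
8 | (3S,4R)-4-isobutyl-3-isopropyl-5,7-dimethoxychroman-2-one (cis) | CC(C)C[C@H]1c2c(OC)cc(OC)cc2OC(=O)[C@H]1C(C)C | intermediate (not isolated)
9 | (3R,4R)-4-isobutyl-3-isopropyl-5,7-dimethoxychroman-2-one (trans) | CC(C)C[C@H]1c2c(OC)cc(OC)cc2OC(=O)[C@@H]1C(C)C | intermediate
10 | (3R,4R)-4-isobutyl-3-isopropyl-5,7-dimethoxychroman-2-ol, mixture of anomers | CC(C)C[C@H]1c2c(OC)cc(OC)cc2OC(O)[C@@H]1C(C)C | intermediate
11 | 1,3,5-trimethoxybenzene | COc1cc(OC)cc(OC)c1 | starting material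
12 | 2,4,6-trimethoxyphenyllithium | [Li]c1c(OC)cc(OC)cc1OC | intermediate (not isolated)
13 | 2-[(2R,3R)-1-hydroxy-5-methyl-2-(propan-2-yl)-1-(2,4,6-trimethoxyphenyl)hexan-3-yl]-3,5-dimethoxyphenol, both C1 epimers | CC(C)C[C@@H](c1c(OC)cc(OC)cc1O)[C@@H](C(C)C)C(O)c1c(OC)cc(OC)cc1OC | intermediate
14 | (2R,3R,4R)-4-isobutyl-3-isopropyl-5,7-dimethoxy-2-(2,4,6-trimethoxyphenyl)chroman | CC(C)C[C@H]1c2c(OC)cc(OC)cc2O[C@@H](c2c(OC)cc(OC)cc2OC)[C@@H]1C(C)C | intermediate
15 | (2R,3R,4R)-2-(3,5-diformyl-2,4,6-trimethoxyphenyl)-4-isobutyl-3-isopropyl-5,7-dimethoxychroman-6,8-dicarbaldehyde | CC(C)C[C@H]1c2c(OC)c(C=O)c(OC)c(C=O)c2O[C@@H](c2c(OC)c(C=O)c(OC)c(C=O)c2OC)[C@@H]1C(C)C | intermediate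
16 | sideroxylonal C, (2R,3R,4R)-2-(3,5-diformyl-2,4,6-trihydroxyphenyl)-5,7-dihydroxy-4-isobutyl-3-isopropylchroman-6,8-dicarbaldehyde | CC(C)C[C@H]1c2c(O)c(C=O)c(O)c(C=O)c2O[C@@H](c2c(O)c(C=O)c(O)c(C=O)c2O)[C@@H]1C(C)C | target

## Step count and least certain steps

Total step count: 9. Longest linear sequence: 9 steps (1 to 16); 4 and 11 are commercial and enter directly.

**Step 7 (key step).**
- Risk: the reversible closure may not converge on one C2 isomer as cleanly as the conformational argument suggests, because the pseudo-equatorial isobutyl group of the all-trans isomer is pressed against the C5 methoxy group. The cation may also lose the C3 proton and be re-protonated, which would scramble C3. Intermolecular Friedel–Crafts alkylation of the very nucleophilic ring A would give oligomers.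
- Fallback: it sets out from 13 and returns at 14 with no new compound. The ring is closed by Mitsunobu cyclodehydration (PPh3, diisopropyl azodicarboxylate, THF, 0 °C). The medium is neutral and the closure irreversible, so nothing can re-ionise O1–C2 or protonate an alkene. The alkoxyphosphonium of so electron-rich a benzylic alcohol is expected to ionise, so both carbinol epimers still converge. C2 is then set under kinetic control by the same allylic-strain preference, not by equilibration.

**Step 8.**
- Risk: TiCl4 may ionise O1–C2 before ring B has been deactivated, leading to ring opening, elimination or alkylation of a second molecule. The fourth formylation may stall on the doubly deactivated rings. Loss of methyl groups ortho to new aldehydes would be harmless, since step 9 removes them all.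
- Fallback: it sets out from 14 and returns at 15. A Vilsmeier–Haack reaction (POCl3, DMF, 0 → 60 °C; aq. NaOAc) puts one formyl group on each ring without a strong Lewis acid. It should give (2R,3R,4R)-2-(3-formyl-2,4,6-trimethoxyphenyl)-4-isobutyl-3-isopropyl-5,7-dimethoxychroman-8-carbaldehyde F1 (a C6 regioisomer on ring A would converge). F1 no longer ionises easily and is taken to 15 with Cl2CHOMe/TiCl4 as in step 8.

**Step 1.**
- Risk: conversion may be low because two donor groups reduce the electrophilicity of C4. Facial discrimination may be poor because the C5 methoxy group crowds the site of attack. 1,2-Addition to the lactone may compete.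
- Fallback: it sets out from 1 and 2 and returns at 3. A racemic copper-catalysed addition (CuI 10 mol%, TMSCl, THF, −40 °C) gives racemic 4-isobutyl-5,7-dimethoxychroman-2-one F2. Aminolysis with (S)-1-phenylethylamine (toluene, 80 °C) gives 3-(2-hydroxy-4,6-dimethoxyphenyl)-5-methyl-N-[(1S)-1-phenylethyl]hexanamide F3 as two diastereomers. The (3R)-diastereomer of F3 is separated by chromatography or crystallisation and relactonised (p-TsOH·H2O, toluene, reflux) to 3.

**Step 9.**
- Risk: Lewis-acid opening of O1–C2 with loss of the C2 configuration; reaction of BBr3 at the aldehydes; incomplete cleavage of the last ether.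
- Fallback: it sets out from 15 and returns at 16 with no new compound. The methyl groups are removed by nucleophilic attack of a thiolate at the methyl carbons (EtSNa, DMF, 100 °C; acidic work-up). The ether oxygens are not activated, so O1–C2 cannot ionise.

**Step 4.**
- Risk: hydrogenation of the hindered tetrasubstituted alkene may be slow, and the base equilibrium at C3 may be less one-sided than expected.
- Fallback: it sets out from 5, whose C3 is already trans from the kinetic aldol addition, and returns at 9. Acylation with methyl chlorooxoacetate (pyridine, DMAP, CH2Cl2, 0 °C) gives methyl 2-[(3S,4R)-4-isobutyl-5,7-dimethoxy-2-oxochroman-3-yl]propan-2-yl oxalate F4. Barton–McCombie-type radical deoxygenation (Bu3SnH, AIBN, toluene, 110 °C) replaces the tertiary C–O bond by C–H. C3 never becomes trigonal, so its configuration is kept under kinetic control.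

**Step 6.**
- Risk: the basic, doubly ortho-substituted aryllithium may enolise the hindered branched aldehyde, with loss of the C3 configuration and return of lactol, or addition may be slow for steric reasons.
- Fallback: it sets out from 9 and returns at 13. Aryllithium 12 (from 11 and n-BuLi) is added to the lactone carbonyl of 9 at −78 °C to give (2R,3R)-3-(2-hydroxy-4,6-dimethoxyphenyl)-5-methyl-2-(propan-2-yl)-1-(2,4,6-trimethoxyphenyl)hexan-1-one F5; a second addition is blocked by the two ortho-methoxy groups. The ketone is reduced with LiAlH4 (THF, 0 °C) to 13 as a mixture of carbinol epimers, both of which serve.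

## Further compounds

F0 | step 7 | none | none
F1 | step 8 | (2R,3R,4R)-2-(3-formyl-2,4,6-trimethoxyphenyl)-4-isobutyl-3-isopropyl-5,7-dimethoxychroman-8-carbaldehyde | CC(C)C[C@H]1c2c(OC)cc(OC)c(C=O)c2O[C@@H](c2c(OC)cc(OC)c(C=O)c2OC)[C@@H]1C(C)C
F2 | step 1 | racemic 4-isobutyl-5,7-dimethoxychroman-2-one | CC(C)CC1CC(=O)Oc2cc(OC)cc(OC)c21
F3 | step 1 | 3-(2-hydroxy-4,6-dimethoxyphenyl)-5-methyl-N-[(1S)-1-phenylethyl]hexanamide, both C3 epimers | CC(C)CC(CC(=O)N[C@@H](C)c1ccccc1)c1c(OC)cc(OC)cc1O
F0 | step 9 | none | none
F4 | step 4 | methyl 2-[(3S,4R)-4-isobutyl-5,7-dimethoxy-2-oxochroman-3-yl]propan-2-yl oxalate | CC(C)C[C@H]1c2c(OC)cc(OC)cc2OC(=O)[C@@H]1C(C)(C)OC(=O)C(=O)OC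
F5 | step 6 | (2R,3R)-3-(2-hydroxy-4,6-dimethoxyphenyl)-5-methyl-2-(propan-2-yl)-1-(2,4,6-trimethoxyphenyl)hexan-1-one | CC(C)C[C@@H](c1c(OC)cc(OC)cc1O)[C@@H](C(C)C)C(=O)c1c(OC)cc(OC)cc1OC
A1 | alternative 1 | (2R,3R,4R)-3-isopropyl-5,7-dimethoxy-4-(2-methylprop-1-enyl)-2-(2,4,6-trimethoxyphenyl)chroman | CC(C)=C[C@H]1c2c(OC)cc(OC)cc2O[C@@H](c2c(OC)cc(OC)cc2OC)[C@@H]1C(C)C
A2 | alternative 1 | 2-[(3,5-dimethoxyphenoxy)(methoxy)methyl]-1,3,5-trimethoxybenzene | COC(Oc1cc(OC)cc(OC)c1)c1c(OC)cc(OC)cc1OC
A3 | alternative 1 | (E)-2,6-dimethylhepta-2,4-diene | CC(C)/C=C/C=C(C)C
A4 | alternative 2 | dimethyl 2,4,6-trihydroxy-5-[(2R,3R,4R)-4-isobutyl-3-isopropyl-5,7-dimethoxychroman-2-yl]isophthalate | CC(C)C[C@H]1c2c(OC)cc(OC)cc2O[C@@H](c2c(O)c(C(=O)OC)c(O)c(C(=O)OC)c2O)[C@@H]1C(C)C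
A5 | alternative 2 | dimethyl 2-[(2R,3R,4R)-4-isobutyl-3-isopropyl-5,7-dimethoxychroman-2-yl]malonate | CC(C)C[C@H]1c2c(OC)cc(OC)cc2O[C@@H](C(C(=O)OC)C(=O)OC)[C@@H]1C(C)C
A6 | alternative 2 | dimethyl 3-oxopentanedioate | COC(=O)CC(=O)CC(=O)OC
A7 | alternative 3 | (3R,4R)-4-isobutyl-3-isopropyl-5,7-dimethoxychroman-2-ol, mixture of anomers | CC(C)C[C@H]1c2c(OC)cc(OC)cc2OC(O)[C@@H]1C(C)C
A8 | alternative 3 | (E)-2-isopropyl-5-methylhex-2-enal | CC(C)C/C=C(/C=O)C(C)C
A9 | alternative 3 | 3,5-dimethoxyphenol | COc1cc(O)cc(OC)c1
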